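**Retrosynthetic overview** (lactone ring atoms O1, C2 carbonyl, C3, C4, C5; left chain C2′–C6′ from C5; right chain C1″–C8″ from C3)
1. Target 35 is cut at C3–C1″ into lactone 23 and dienyl iodide 31 (an Evans syn-aldol fragment), joined by palladium-catalysed α-alkenylation of the lactone zinc enolate; desilylation comes last.
2. Feature used: in the lactone ring the oxygen-bearing C5 is the allylic terminus of the left (2E,4E)-diene and stands γ to the C2 carboxyl carbon, so the lactone is masked as cyclopropane 20 (C3–C4–C5, two tert-butyl esters on C3). Heterolysis of the temporary C3–C5 bond and O1–C5 closure give 21, and decarboxylation gives 23.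
3. Cyclopropane 20 comes from di-tert-butyl ethylidenemalonate 3 and chiral sulfonium ylide 19 (from dienyl bromide 16); only C4 has to be set there, because C5 is re-formed in the key step.
4. Both dienes come from (E)-3-iodo-2-methylprop-2-en-1-ol 6: Suzuki–Miyaura coupling with boronate 14 on the left (C6′ from an Evans methylation), homologation to dienal 25 and an Evans aldol on the right.
5. Ring order: cyclopropane (step 11), then the lactone by its opening (step 12); no other ring is formed.

Key step: step 12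

Remark (assumption on the chemistry): the (1R,4R,5R) antipode of isothiocineole is taken to deliver the (3R) methyl-bearing centre of cyclopropane 20 in step 11; should a trial run show the opposite sense, the (1S,4S,5S) antipode is used in its place and nothing else changes.

Step 1
Reactants: 1 di-tert-butyl malonate; 2 acetaldehyde
Product: 3 di-tert-butyl 2-ethylidenemalonate
Conditions: TiCl4, pyridine, THF, 0 °C to rt
Reagents that add atoms: none
Why: Knoevenagel condensation in which TiCl4 activates acetaldehyde and takes up the water while pyridine deprotonates the malonate and buffers the medium, so the tert-butyl esters should survive; no stereocentre is formed.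

Step 2
Reactants: 4 prop-2-yn-1-ol
Product: 6 (E)-3-iodo-2-methylprop-2-en-1-ol, via alkenylalane 5 (not isolated)
Conditions: AlMe3, Cp2ZrCl2 (25 mol %), CH2Cl2, 0 °C to rt; I2, THF, −30 °C; aq. K2CO3
Reagents that add atoms: trimethylaluminium, SMILES C[Al](C)C; iodine, SMILES II
Why: Zirconium-catalysed carboalumination (Negishi) should add methyl and aluminium syn across the alkyne with methyl on the internal carbon, and iodinolysis with retention gives the E iodide.

Step 3
Reactants: 7 (R)-4-benzyloxazolidin-2-one; 8 hexanoyl chloride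
Product: 9 (R)-4-benzyl-3-hexanoyloxazolidin-2-one
Conditions: n-BuLi, THF, −78 °C; then 8, −78 to 0 °C
Reagents that add atoms: none
Why: N-acylation of the lithiated oxazolidinone by the acid chloride (acyl substitution), which leaves the auxiliary centre untouched.

Step 4
Reactants: 9 (R)-4-benzyl-3-hexanoyloxazolidin-2-one
Product: 11 (R)-4-benzyl-3-[(R)-2-methylhexanoyl]oxazolidin-2-one, via sodium enolate 10 (not isolated)
Conditions: NaN(SiMe3)2, THF, −78 °C; MeI, −78 to −40 °C
Reagents that add atoms: iodomethane, SMILES CI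
Why: Evans alkylation, in which the chelated Z-enolate is methylated on the face opposite the benzyl group, which should set the (R) centre that becomes C6′.

Step 5
Reactants: 11 (R)-4-benzyl-3-[(R)-2-methylhexanoyl]oxazolidin-2-one
Product: 12 (R)-2-methylhexan-1-ol
Conditions: LiBH4, MeOH (1 equiv), Et2O, 0 °C
Reagents that add atoms: none
Why: Hydride reduction of the exocyclic imide carbonyl releases the alcohol and the auxiliary without epimerising the α-centre.

Step 6
Reactants: 12 (R)-2-methylhexan-1-ol
Product: 13 (R)-2-methylhexanal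
Conditions: TEMPO (10 mol %), PhI(OAc)2, CH2Cl2, rt
Reagents that add atoms: none
Why: Oxoammonium-mediated oxidation under near-neutral conditions stops at the aldehyde and should not epimerise the α-stereocentre; the volatile aldehyde is used directly.

Step 7
Reactants: 13 (R)-2-methylhexanal
Product: 14 2-[(1E,3R)-3-methylhept-1-en-1-yl]-4,4,5,5-tetramethyl-1,3,2-dioxaborolane
Conditions: CrCl2 (8 equiv), Cl2CHBpin (2 equiv), LiI (4 equiv), THF, rt
Reagents that add atoms: 2-(dichloromethyl)-4,4,5,5-tetramethyl-1,3,2-dioxaborolane, SMILES ClC(Cl)B1OC(C)(C)C(C)(C)O1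
Why: Takai–Utimoto-type olefination with a geminal dichromium boryl reagent is E-selective for α-branched aldehydes and mild enough to keep the α-centre.

Step 8
Reactants: 14 2-[(1E,3R)-3-methylhept-1-en-1-yl]-4,4,5,5-tetramethyl-1,3,2-dioxaborolane; 6 (E)-3-iodo-2-methylprop-2-en-1-ol
Product: 15 (2E,4E,6R)-2,6-dimethyldeca-2,4-dien-1-ol
Conditions: Pd(PPh3)4 (5 mol %), 2 M aq. NaOH, THF, 50 °C
Reagents that add atoms: none
Why: Suzuki–Miyaura coupling of an alkenylboronate with an alkenyl iodide proceeds with retention at both alkenes and tolerates the free allylic alcohol.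

Step 9
Reactants: 15 (2E,4E,6R)-2,6-dimethyldeca-2,4-dien-1-ol
Product: 16 (2E,4E,6R)-1-bromo-2,6-dimethyldeca-2,4-diene
Conditions: CBr4, PPh3, CH2Cl2, −20 °C; short silica filtration, used at once
Reagents that add atoms: tetrabromomethane, SMILES BrC(Br)(Br)Br
Why: Appel reaction, an SN2 displacement at the primary allylic carbon under neutral conditions at low temperature, should keep the bromide at C1 and the diene geometry.

Step 10
Reactants: 16 (2E,4E,6R)-1-bromo-2,6-dimethyldeca-2,4-diene; 17 (1R,4R,5R)-isothiocineole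
Product: 18 (1R,4R,5R)-6-[(2E,4E,6R)-2,6-dimethyldeca-2,4-dien-1-yl]-4,7,7-trimethyl-6-thiabicyclo[3.2.1]octan-6-ium triflate
Conditions: LiOTf, CH2Cl2/H2O, rt
Reagents that add atoms: lithium trifluoromethanesulfonate, SMILES [Li+].[O-]S(=O)(=O)C(F)(F)F
Why: SN2 S-alkylation of the sulfide by the allylic bromide, driven by exchange of bromide for non-nucleophilic triflate in the two-phase medium; alkylation on the less hindered sulfur lone pair should give one sulfonium diastereomer.

Step 11
Reactants: 18 sulfonium triflate; 3 di-tert-butyl 2-ethylidenemalonate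
Product: 20 di-tert-butyl (2S,3R)-3-methyl-2-[(2E,4E,6R)-6-methyldeca-2,4-dien-2-yl]cyclopropane-1,1-dicarboxylate, via sulfonium ylide 19 (not isolated)
Conditions: KN(SiMe3)2, THF, −78 °C; then 3, −78 to −20 °C
Reagents that add atoms: none
Why: Michael-initiated ring closure of a sulfonium allylide (Corey–Chaykovsky-type cyclopropanation), in which the ylide α-carbon should add to the β-carbon of 3 and the malonate anion then displace the sulfide by 3-exo-tet closure under base-only conditions that leave the dienylcyclopropane intact; the rigid bicyclic sulfide exposes one face of the ylide carbon and the anti arrangement of the dienyl group and the β-methyl group sets the methyl-bearing centre as (3R), the only ring centre of 20 carried into the target.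

Step 12
Reactants: 20 di-tert-butyl (2S,3R)-3-methyl-2-[(2E,4E,6R)-6-methyldeca-2,4-dien-2-yl]cyclopropane-1,1-dicarboxylate
Product: 21 tert-butyl (3S,4S,5S)-4-methyl-5-[(2E,4E,6R)-6-methyldeca-2,4-dien-2-yl]-2-oxotetrahydrofuran-3-carboxylate
Conditions: Sc(OTf)3 (10 mol %), CH2Cl2, 0 °C to rt
Reagents that add atoms: none
Why: Sc(OTf)3 should chelate the geminal diester of 20 and heterolyse the C1–C2 bond of the cyclopropane (lactone C3–C5), giving a scandium malonate enolate at C3 and a pentadienyl cation whose near terminus is C5; the carbonyl oxygen of one tert-butyl ester captures C5, the resulting dialkoxycarbenium ion loses isobutene, and the proton set free quenches the enolate at C3. The closest known reaction type is the acid-promoted ring-opening lactonisation of 2-vinyl- and 2-arylcyclopropane-1,1-dicarboxylic acids and esters to 5-substituted 2-oxotetrahydrofuran-3-carboxylates. The lactone ring (O1, C2, C3, C4, C5) closes by 5-exo attack of oxygen on the cation terminus C5, which forms the O1–C5 bond, whereas attack at the distal termini C3′ and C5′ would need seven- and nine-membered rings. C5 is controlled by the untouched C4 centre, the dienyl group taking the side anti to the C4 methyl group, and because the allylic C5–O1 bond can re-ionise under the same catalyst the trans isomer is also the thermodynamic outcome; C3 is protonated syn to the C4 methyl group, stays epimerisable and is removed in step 13. The step needs O- over C-capture and retention of the (E,E)-diene: the 2′-methyl group keeps the cation in the extended shape in which the enolate carbon cannot reach C3′ (no cyclopentene), the E,E form is the most stable one on recombination, and only the C4 configuration of 20 matters since C5 is re-formed.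

Step 13
Reactants: 21 tert-butyl (3S,4S,5S)-4-methyl-5-[(2E,4E,6R)-6-methyldeca-2,4-dien-2-yl]-2-oxotetrahydrofuran-3-carboxylate
Product: 23 (4S,5S)-4-methyl-5-[(2E,4E,6R)-6-methyldeca-2,4-dien-2-yl]dihydrofuran-2(3H)-one, via carboxylic acid 22 (not isolated)
Conditions: TFA/CH2Cl2 (1:5), 0 °C; evaporation; toluene, 100 °C
Reagents that add atoms: none
Why: Acidolysis of the remaining tert-butyl ester gives an α-carboxy lactone that should lose CO2 through a six-membered transition state on warming (malonic half-ester decarboxylation); C4 and C5 are not involved and C3 becomes a methylene group.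

Step 14
Reactants: 6 (E)-3-iodo-2-methylprop-2-en-1-ol
Product: 25 (2E,4E)-5-iodo-4-methylpenta-2,4-dienal, via iodoenal 24 (not isolated)
Conditions: MnO2, CH2Cl2, rt; filtration; Ph3P=CHCHO, toluene, 60 °C
Reagents that add atoms: (triphenylphosphoranylidene)acetaldehyde, SMILES O=CC=P(c1ccccc1)(c1ccccc1)c1ccccc1
Why: MnO2 oxidises the allylic alcohol selectively to the volatile iodoenal, which is trapped without isolation in a Wittig reaction with the formyl-stabilised ylide to give the E enal; the trisubstituted iodoalkene keeps its geometry.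

Step 15
Reactants: 26 (R)-4-benzyl-3-propionyloxazolidin-2-one; 25 (2E,4E)-5-iodo-4-methylpenta-2,4-dienal
Product: 28 (R)-4-benzyl-3-[(2R,3S,4E,6E)-3-hydroxy-7-iodo-2,6-dimethylhepta-4,6-dienoyl]oxazolidin-2-one, via boron enolate 27 (not isolated)
Conditions: n-Bu2BOTf, i-Pr2NEt, CH2Cl2, 0 °C; 25, −78 to 0 °C; H2O2, MeOH, pH 7 buffer
Reagents that add atoms: none
Why: Evans syn aldol, in which the Z-boron enolate reacts through a closed chair transition state (Zimmerman–Traxler) on the face away from the benzyl group, which should set (2R,3S), that is C6″ (R) and C5″ (S) of the target.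

Step 16
Reactants: 28 (R)-4-benzyl-3-[(2R,3S,4E,6E)-3-hydroxy-7-iodo-2,6-dimethylhepta-4,6-dienoyl]oxazolidin-2-one
Product: 29 (2R,3S,4E,6E)-3-hydroxy-7-iodo-N-methoxy-N,2,6-trimethylhepta-4,6-dienamide
Conditions: MeONHMe·HCl, AlMe3, THF, −20 to 0 °C
Reagents that add atoms: N,O-dimethylhydroxylamine hydrochloride, SMILES CNOC.Cl
Why: Aluminium amide aminolysis of the imide (Weinreb amide formation), in which the free β-hydroxyl binds aluminium and directs attack to the exocyclic carbonyl, so the auxiliary should leave without retro-aldol cleavage or epimerisation.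

Step 17
Reactants: 29 (2R,3S,4E,6E)-3-hydroxy-7-iodo-N-methoxy-N,2,6-trimethylhepta-4,6-dienamide
Product: 30 (2R,3S,4E,6E)-7-iodo-N-methoxy-N,2,6-trimethyl-3-(triethylsilyloxy)hepta-4,6-dienamide
Conditions: Et3SiCl, imidazole, CH2Cl2, 0 °C
Reagents that add atoms: chlorotriethylsilane, SMILES CC[Si](Cl)(CC)CC
Why: Silylation of the secondary allylic alcohol; the triethylsilyl ether should survive the Grignard and enolate steps and leave under buffered fluoride at the end.

Step 18
Reactants: 30 (2R,3S,4E,6E)-7-iodo-N-methoxy-N,2,6-trimethyl-3-(triethylsilyloxy)hepta-4,6-dienamide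
Product: 31 (3R,4S,5E,7E)-8-iodo-3,7-dimethyl-4-(triethylsilyloxy)octa-5,7-dien-2-one
Conditions: MeMgBr, THF, 0 °C; aq. NH4Cl
Reagents that add atoms: methylmagnesium bromide, SMILES C[Mg]Br
Why: Ketone synthesis from the N-methoxy-N-methylamide, where the chelated tetrahedral intermediate prevents over-addition and the alkenyl iodide should not exchange with MeMgBr at 0 °C.

Step 19
Reactants: 23 (4S,5S)-4-methyl-5-[(2E,4E,6R)-6-methyldeca-2,4-dien-2-yl]dihydrofuran-2(3H)-one; 31 (3R,4S,5E,7E)-8-iodo-3,7-dimethyl-4-(triethylsilyloxy)octa-5,7-dien-2-one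
Product: 34 (3S,4S,5S)-3-[(1E,3E,5S,6R)-2,6-dimethyl-7-oxo-5-(triethylsilyloxy)octa-1,3-dien-1-yl]-4-methyl-5-[(2E,4E,6R)-6-methyldeca-2,4-dien-2-yl]dihydrofuran-2(3H)-one, via lithium enolate 32 (not isolated), via zinc enolate 33 (not isolated)
Conditions: LiN(SiMe3)2, THF, −78 °C; ZnCl2, −78 to 0 °C; 31, Pd(P(t-Bu)3)2 (5 mol %), THF, rt
Reagents that add atoms: none
Why: Palladium-catalysed α-alkenylation of an ester enolate (Negishi-type coupling of a zinc enolate with an alkenyl iodide), in which oxidative addition of zerovalent palladium retains the (E,E)-geometry and reductive elimination from the C-bound palladium enolate should form the C3–C1″ bond anti to the C4 methyl group, the trans,trans arrangement also being thermodynamically preferred at the epimerisable C3; the weakly basic zinc enolate should tolerate the methyl ketone and not move the new double bond into conjugation.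

Step 20
Reactants: 34 triethylsilyl ether of the target
Product: 35 (3S,4S,5S)-3-[(1E,3E,5S,6R)-5-hydroxy-2,6-dimethyl-7-oxoocta-1,3-dien-1-yl]-4-methyl-5-[(2E,4E,6R)-6-methyldeca-2,4-dien-2-yl]dihydrofuran-2(3H)-one (CNP0320265.2)
Conditions: HF·pyridine, pyridine, THF, 0 °C
Reagents that add atoms: none
Why: Fluoride-mediated cleavage of the triethylsilyl ether under pyridine-buffered conditions should free the C5″ hydroxyl without β-elimination or retro-aldol cleavage of the ketol and without epimerisation at C3 or C6″.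

**Compound list**
1 | di-tert-butyl malonate | CC(C)(C)OC(=O)CC(=O)OC(C)(C)C | starting material
2 | acetaldehyde | CC=O | starting material
3 | di-tert-butyl 2-ethylidenemalonate | CC=C(C(=O)OC(C)(C)C)C(=O)OC(C)(C)C | intermediate
4 | prop-2-yn-1-ol | C#CCO | starting material
5 | dimethyl[(E)-3-(dimethylalumanyloxy)-2-methylprop-1-en-1-yl]alane (alkenylalane) | C[Al](C)/C=C(\C)CO[Al](C)C | intermediate
6 | (E)-3-iodo-2-methylprop-2-en-1-ol | OC/C(C)=C/I | intermediate
7 | (R)-4-benzyloxazolidin-2-one | O=C1N[C@H](Cc2ccccc2)CO1 | starting material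
8 | hexanoyl chloride | CCCCCC(=O)Cl | starting material
9 | (R)-4-benzyl-3-hexanoyloxazolidin-2-one | CCCCCC(=O)N1[C@H](Cc2ccccc2)COC1=O | intermediate
10 | sodium (Z)-enolate of 9 | CCCC/C=C(\[O-])N1[C@H](Cc2ccccc2)COC1=O.[Na+] | intermediate
11 | (R)-4-benzyl-3-[(R)-2-methylhexanoyl]oxazolidin-2-one | CCCC[C@@H](C)C(=O)N1[C@H](Cc2ccccc2)COC1=O | intermediate
12 | (R)-2-methylhexan-1-ol | CCCC[C@@H](C)CO | intermediate
13 | (R)-2-methylhexanal | CCCC[C@@H](C)C=O | intermediate
14 | 2-[(1E,3R)-3-methylhept-1-en-1-yl]-4,4,5,5-tetramethyl-1,3,2-dioxaborolane | CCCC[C@@H](C)/C=C/B1OC(C)(C)C(C)(C)O1 | intermediate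
15 | (2E,4E,6R)-2,6-dimethyldeca-2,4-dien-1-ol | CCCC[C@@H](C)/C=C/C=C(\C)CO | intermediate
16 | (2E,4E,6R)-1-bromo-2,6-dimethyldeca-2,4-diene | CCCC[C@@H](C)/C=C/C=C(\C)CBr | intermediate
17 | (1R,4R,5R)-isothiocineole, (1R,4R,5R)-4,7,7-trimethyl-6-thiabicyclo[3.2.1]octane | C[C@@H]1CC[C@@H]2C[C@H]1SC2(C)C | starting material
18 | (1R,4R,5R)-6-[(2E,4E,6R)-2,6-dimethyldeca-2,4-dien-1-yl]-4,7,7-trimethyl-6-thiabicyclo[3.2.1]octan-6-ium triflate (configuration at sulfur not specified) | C[C@@H]1CC[C@@H]2C[C@H]1[S+](C/C(C)=C/C=C/[C@H](C)CCCC)C2(C)C.[O-]S(=O)(=O)C(F)(F)F | intermediate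
19 | sulfonium ylide of 18 | C[C@@H]1CC[C@@H]2C[C@H]1[S+]([CH-]/C(C)=C/C=C/[C@H](C)CCCC)C2(C)C | intermediate
20 | di-tert-butyl (2S,3R)-3-methyl-2-[(2E,4E,6R)-6-methyldeca-2,4-dien-2-yl]cyclopropane-1,1-dicarboxylate | CC(C)(C)OC(=O)C1(C(=O)OC(C)(C)C)[C@H](C)[C@H]1/C(C)=C/C=C/[C@H](C)CCCC | intermediate
21 | tert-butyl (3S,4S,5S)-4-methyl-5-[(2E,4E,6R)-6-methyldeca-2,4-dien-2-yl]-2-oxotetrahydrofuran-3-carboxylate | CCCC[C@@H](C)/C=C/C=C(\C)[C@H]1OC(=O)[C@@H](C(=O)OC(C)(C)C)[C@@H]1C | intermediate
22 | (3R,4S,5S)-4-methyl-5-[(2E,4E,6R)-6-methyldeca-2,4-dien-2-yl]-2-oxotetrahydrofuran-3-carboxylic acid (carboxyl trans to the C4 methyl) | CCCC[C@@H](C)/C=C/C=C(\C)[C@H]1OC(=O)[C@@H](C(=O)O)[C@@H]1C | intermediate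
23 | (4S,5S)-4-methyl-5-[(2E,4E,6R)-6-methyldeca-2,4-dien-2-yl]dihydrofuran-2(3H)-one | CCCC[C@@H](C)/C=C/C=C(\C)[C@H]1OC(=O)C[C@@H]1C | intermediate
24 | (E)-3-iodo-2-methylprop-2-enal | O=C/C(C)=C/I | intermediate
25 | (2E,4E)-5-iodo-4-methylpenta-2,4-dienal | O=C/C=C/C(C)=C/I | intermediate
26 | (R)-4-benzyl-3-propionyloxazolidin-2-one | CCC(=O)N1[C@H](Cc2ccccc2)COC1=O | starting material
27 | (Z)-di-n-butylboron enolate of 26 | C/C=C(\OB(CCCC)CCCC)N1[C@H](Cc2ccccc2)COC1=O | intermediate
28 | (R)-4-benzyl-3-[(2R,3S,4E,6E)-3-hydroxy-7-iodo-2,6-dimethylhepta-4,6-dienoyl]oxazolidin-2-one | I/C=C(C)/C=C/[C@H](O)[C@@H](C)C(=O)N1[C@H](Cc2ccccc2)COC1=O | intermediate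
29 | (2R,3S,4E,6E)-3-hydroxy-7-iodo-N-methoxy-N,2,6-trimethylhepta-4,6-dienamide | I/C=C(C)/C=C/[C@H](O)[C@@H](C)C(=O)N(C)OC | intermediate
30 | (2R,3S,4E,6E)-7-iodo-N-methoxy-N,2,6-trimethyl-3-(triethylsilyloxy)hepta-4,6-dienamide | I/C=C(C)/C=C/[C@H](O[Si](CC)(CC)CC)[C@@H](C)C(=O)N(C)OC | intermediate
31 | (3R,4S,5E,7E)-8-iodo-3,7-dimethyl-4-(triethylsilyloxy)octa-5,7-dien-2-one | I/C=C(C)/C=C/[C@H](O[Si](CC)(CC)CC)[C@@H](C)C(C)=O | intermediate
32 | lithium enolate of 23 | CCCC[C@@H](C)/C=C/C=C(\C)[C@H]1OC(O[Li])=C[C@@H]1C | intermediate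
33 | chlorozinc enolate of 23 | CCCC[C@@H](C)/C=C/C=C(\C)[C@H]1OC(O[Zn]Cl)=C[C@@H]1C | intermediate
34 | (3S,4S,5S)-3-[(1E,3E,5S,6R)-2,6-dimethyl-7-oxo-5-(triethylsilyloxy)octa-1,3-dien-1-yl]-4-methyl-5-[(2E,4E,6R)-6-methyldeca-2,4-dien-2-yl]dihydrofuran-2(3H)-one | CCCC[C@@H](C)/C=C/C=C(\C)[C@H]1OC(=O)[C@@H](/C=C(C)/C=C/[C@H](O[Si](CC)(CC)CC)[C@@H](C)C(C)=O)[C@@H]1C | intermediate
35 | (3S,4S,5S)-3-[(1E,3E,5S,6R)-5-hydroxy-2,6-dimethyl-7-oxoocta-1,3-dien-1-yl]-4-methyl-5-[(2E,4E,6R)-6-methyldeca-2,4-dien-2-yl]dihydrofuran-2(3H)-one | CCCC[C@@H](C)/C=C/C=C(\C)[C@H]1OC(=O)[C@@H](/C=C(C)/C=C/[C@H](O)[C@@H](C)C(C)=O)[C@@H]1C | target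

**Step count**
Total: 20 steps. Longest linear sequence: 13 steps (steps 3 to 13, then 19 and 20).

**Steps most likely to fail**

Step 11 (ylide cyclopropanation). What may go wrong is insufficient facial discrimination by the sulfide in the conjugate addition, which would erode the configuration of the methyl-bearing ring carbon, or proton abstraction from the γ-methyl group of 3 by the basic ylide in place of addition. The fallback sets the methyl-bearing centre by iminium catalysis and builds the diene afterwards. It sets out from malonate 1 and boronate 14 and comes back at cyclopropane 20. Bromination of 1 (NaH, then N-bromosuccinimide) would give di-tert-butyl 2-bromomalonate F1. Its Michael-initiated ring closure with (E)-but-2-enal under (S)-α,α-diphenylprolinol trimethylsilyl ether and 2,6-lutidine would give di-tert-butyl (2R,3R)-2-formyl-3-methylcyclopropane-1,1-dicarboxylate F2. Seyferth–Gilbert homologation (dimethyl (1-diazo-2-oxopropyl)phosphonate, K2CO3, MeOH) would give di-tert-butyl (2S,3R)-2-ethynyl-3-methylcyclopropane-1,1-dicarboxylate F3. Zirconium-catalysed carboalumination (AlMe3, Cp2ZrCl2) and iodinolysis would give di-tert-butyl (2R,3R)-2-[(E)-1-iodoprop-1-en-2-yl]-3-methylcyclopropane-1,1-dicarboxylate F4. Suzuki–Miyaura coupling of F4 with 14 (Pd(PPh3)4, K3PO4, THF/H2O, rt) would give 20.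

Step 12 (ring-opening lactonisation). What may go wrong is loss of the C6′ proton from the pentadienyl cation to give a triene, collapse of the ion pair at carbon instead of oxygen, or attack of the tert-butyl cation or isobutene on the diene. The fallback is a cation-free route to the trans lactone. It sets out from dienol 15 and comes back at lactone 23. Oxidation of 15 with MnO2 would give (2E,4E,6R)-2,6-dimethyldeca-2,4-dienal F5. Asymmetric (E)-crotylboration with the antipode of (E)-crotyldiisopinocampheylborane that attacks the Si face of the aldehyde (expected to be the reagent made from (+)-α-pinene) would give the anti alcohol (3S,4S,5E,7E,9R)-3,5,9-trimethyltrideca-1,5,7-trien-4-ol F6. Hydroboration of the terminal alkene with 9-BBN and oxidation (NaOH, H2O2) would give (3S,4S,5E,7E,9R)-3,5,9-trimethyltrideca-5,7-diene-1,4-diol F7. Oxidative lactonisation of the primary alcohol (TEMPO, PhI(OAc)2) would give 23.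

Step 19 (α-alkenylation). What may go wrong is proton transfer between the enolate and the methyl ketone or the more acidic product, migration of the new C1″=C2″ bond into conjugation with the lactone carbonyl, or poor trans selectivity at C3. The fallback reverses the polarity of the two partners. It sets out from lactone 23 and iodide 31 and comes back at silyl ether 34. Conversion of 23 into its silyl ketene acetal (LiN(SiMe3)2, Me3SiCl) and bromination with N-bromosuccinimide would give (4R,5S)-3-bromo-4-methyl-5-[(2E,4E,6R)-6-methyldeca-2,4-dien-2-yl]dihydrofuran-2(3H)-one F8 as both C3 epimers. Miyaura borylation of 31 (bis(pinacolato)diboron, PdCl2(PPh3)2, KOPh, toluene, 50 °C) would give (3R,4S,5E,7E)-3,7-dimethyl-8-(4,4,5,5-tetramethyl-1,3,2-dioxaborolan-2-yl)-4-(triethylsilyloxy)octa-5,7-dien-2-one F9. Suzuki–Miyaura coupling of the α-bromo lactone F8 with F9 (Pd(OAc)2, P(o-tol)3, K3PO4, THF) would give 34, and the epimerisable C3 should settle trans to the C4 methyl group.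

**Further compounds**
F1 | step 11 | di-tert-butyl 2-bromomalonate | CC(C)(C)OC(=O)C(Br)C(=O)OC(C)(C)C
F2 | step 11 | di-tert-butyl (2R,3R)-2-formyl-3-methylcyclopropane-1,1-dicarboxylate | CC(C)(C)OC(=O)C1(C(=O)OC(C)(C)C)[C@H](C)[C@H]1C=O
F3 | step 11 | di-tert-butyl (2S,3R)-2-ethynyl-3-methylcyclopropane-1,1-dicarboxylate | CC(C)(C)OC(=O)C1(C(=O)OC(C)(C)C)[C@H](C)[C@H]1C#C
F4 | step 11 | di-tert-butyl (2R,3R)-2-[(E)-1-iodoprop-1-en-2-yl]-3-methylcyclopropane-1,1-dicarboxylate | CC(C)(C)OC(=O)C1(C(=O)OC(C)(C)C)[C@H](C)[C@H]1/C(C)=C/I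
F5 | step 12 | (2E,4E,6R)-2,6-dimethyldeca-2,4-dienal | CCCC[C@@H](C)/C=C/C=C(\C)C=O
F6 | step 12 | (3S,4S,5E,7E,9R)-3,5,9-trimethyltrideca-1,5,7-trien-4-ol | CCCC[C@@H](C)/C=C/C=C(\C)[C@@H](O)[C@@H](C)C=C
F7 | step 12 | (3S,4S,5E,7E,9R)-3,5,9-trimethyltrideca-5,7-diene-1,4-diol | CCCC[C@@H](C)/C=C/C=C(\C)[C@@H](O)[C@@H](C)CCO
F8 | step 19 | (4R,5S)-3-bromo-4-methyl-5-[(2E,4E,6R)-6-methyldeca-2,4-dien-2-yl]dihydrofuran-2(3H)-one (both C3 epimers) | CCCC[C@@H](C)/C=C/C=C(\C)[C@H]1OC(=O)C(Br)[C@@H]1C
F9 | step 19 | (3R,4S,5E,7E)-3,7-dimethyl-8-(4,4,5,5-tetramethyl-1,3,2-dioxaborolan-2-yl)-4-(triethylsilyloxy)octa-5,7-dien-2-one | CC(=O)[C@H](C)[C@@H](O[Si](CC)(CC)CC)/C=C/C(C)=C/B1OC(C)(C)C(C)(C)O1
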